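**Retrosynthetic overview**

- Gancaonin J ⇐ its ring B mesylate (hydroxide cleavage of the aryl sulfonate) ⇐ the 3',5'-diallyl dihydrochalcone (two cross-metatheses with 2-methylbut-2-ene turn allyl into prenyl).
- 3',5'-Diallyl compound ⇐ 2',4'-bis(allyl ether): two thermal [3,3] shifts carry both allyl groups from O2' and O4' to carbon, forming C3'–CH2 and C5'–CH2.
- Bis(allyl ether) ⇐ 2',4'-dihydroxy ketone + two equivalents of allyl bromide; ketone ⇐ resorcinol + 3-[4-(methanesulfonyloxy)phenyl]propanoic acid (C1'–C(=O) bond by BF3·OEt2 acylation, before any alkene exists) ⇐ 3-(4-hydroxyphenyl)propanoic acid.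
- Feature the plan rests on: in ring A, C3' lies between O2' and O4', and C5' is ortho to O4' and para to O2'; C1' carries the acyl group and C6' is meta to both oxygens, so only C3' and C5' can keep an allyl group that leaves oxygen.
- No ring is formed; both benzene rings are bought, and the target has no stereocenter.

Key step: step 4

Assumption: ring A is numbered with C1' at the acyl-bearing carbon and oxygens on C2' and C4'; ring B is the 4-oxygenated ring. In step 4 one order of the two allyl shifts is written out, and the other orders should converge on the same product.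

**Route**

Step 1
Reactants: 1 3-(4-hydroxyphenyl)propanoic acid
Product: 2 3-[4-(methanesulfonyloxy)phenyl]propanoic acid
Conditions: MsCl (2.5 equiv), 2 M aq. NaOH, THF, 0 °C; then aq. HCl to pH 2
Reagents that add atoms: methanesulfonyl chloride, CS(=O)(=O)Cl
Why: Schotten–Baumann O-sulfonylation, in which the phenoxide is sulfonylated much faster than the carboxylate and any mixed carboxylic–sulfonic anhydride is hydrolysed in the aqueous base, so acidification should return the free acid with the ring B phenol masked as a mesylate that tolerates Lewis acid, heat and ruthenium carbenes.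

Step 2
Reactants: 2 3-[4-(methanesulfonyloxy)phenyl]propanoic acid; 3 resorcinol
Product: 5 2',4'-dihydroxy-4-(methanesulfonyloxy)dihydrochalcone [1-(2,4-dihydroxyphenyl)-3-(4-methanesulfonyloxyphenyl)propan-1-one], via difluoroboron chelate 4 (not isolated)
Conditions: BF3·OEt2 (neat, about 6 equiv), 85 °C, Ar; then H2O, 0 °C to 50 °C
Reagents that add atoms: none
Why: Friedel–Crafts acylation of a phenol with a free carboxylic acid promoted by BF3·OEt2, in which resorcinol is attacked at C4 (para to one hydroxyl, ortho to the other), the mesylated ring B is too deactivated to compete, and the ketone is held as its difluoroboron chelate 4 until water releases 5.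

Step 3
Reactants: 5 2',4'-dihydroxy-4-(methanesulfonyloxy)dihydrochalcone; 6 allyl bromide (two equivalents are consumed, one per ring A hydroxyl)
Product: 7 2',4'-bis(allyloxy)-4-(methanesulfonyloxy)dihydrochalcone
Conditions: allyl bromide (3 equiv), K2CO3 (4 equiv), DMF, 60 °C
Reagents that add atoms: allyl bromide (second equivalent of 6), C=CCBr
Why: Twofold Williamson ether synthesis, in which carbonate deprotonates both ring A phenols and each phenoxide displaces bromide from one molecule of allyl bromide (the 4'-OH first, the hydrogen-bonded 2'-OH more slowly but fully in warm DMF with excess halide), while the aryl mesylate and the ketone α-CH2 are inert to this weak base.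

Step 4
Reactants: 7 2',4'-bis(allyloxy)-4-(methanesulfonyloxy)dihydrochalcone
Product: 11 3',5'-diallyl-2',4'-dihydroxy-4-(methanesulfonyloxy)dihydrochalcone, via C3'-allyl dienone 8 (not isolated), via 3'-allyl-4'-allyloxy-2'-hydroxy ketone 9 (not isolated), via C5'-allyl dienone 10 (not isolated)
Conditions: 1,2-dichlorobenzene (degassed, 0.05 M), 200 °C, sealed tube, Ar
Reagents that add atoms: none
Why: Aromatic Claisen rearrangement: the allyl group on O2' shifts by a concerted [3,3] process through a chair-like six-membered transition state to C3', its only ortho carbon bearing hydrogen, giving dienone 8, which enolizes to the hydrogen-bonded phenol 9; the allyl group on O4' then shifts in the same way to C5' through dienone 10, which enolizes to 11. The closest known reaction types are the thermal ortho-Claisen rearrangement of allyl aryl ethers and the para-Claisen (Claisen–Cope) sequence that takes over when an ortho carbon is substituted. No ring is closed and no stereocenter remains, because the sp3 carbons of 8 and 10 become aromatic again on enolization. The step needs positional selectivity only, and ring A supplies it: a dienone formed at the acyl-bearing C1', or at C3' once that carbon is filled, cannot enolize and either reverts to the ether or passes its allyl group on by a Cope shift to C5', while C6' is meta to both oxygens and out of reach of any [3,3] path. Because an unsubstituted allyl group is the same after one allylic inversion or two, the direct and the relayed paths give the identical substituent, so every order of events should end in 11. Ring B carries no allyl ether and its mesylate is thermally inert, so it should take no part.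

Step 5
Reactants: 11 3',5'-diallyl-2',4'-dihydroxy-4-(methanesulfonyloxy)dihydrochalcone; 12 2-methylbut-2-ene (two equivalents are consumed, one per allyl group)
Product: 13 2',4'-dihydroxy-4-(methanesulfonyloxy)-3',5'-bis(3-methylbut-2-enyl)dihydrochalcone
Conditions: second-generation Grubbs catalyst RuCl2(=CHPh)(PCy3)(H2IMes) (10 mol %), CH2Cl2/2-methylbut-2-ene (1:1, large excess), 35 °C, Ar
Reagents that add atoms: 2-methylbut-2-ene (second equivalent of 12), CC=C(C)C
Why: Twofold olefin cross-metathesis, in which each terminal allyl alkene exchanges its CH2 terminus for the isopropylidene end of one molecule of 2-methylbut-2-ene with loss of propene, the trisubstituted prenyl alkene formed is slow to re-enter the cycle, the large excess of the partner pushes both allyl groups to prenyl, and free phenols, the ketone and the aryl mesylate are tolerated by the ruthenium carbene.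

Step 6
Reactants: 13 2',4'-dihydroxy-4-(methanesulfonyloxy)-3',5'-bis(3-methylbut-2-enyl)dihydrochalcone
Product: 14 Gancaonin J [2',4',4-trihydroxy-3',5'-bis(3-methylbut-2-enyl)dihydrochalcone]
Conditions: 2 M aq. NaOH, 1,4-dioxane, 60 °C, Ar; then dilute aq. HCl to pH 5, 0 °C
Reagents that add atoms: none
Why: Base cleavage of an aryl methanesulfonate (hydroxide attack at sulfur or E1cB loss of sulfene), which should free the ring B phenoxide while the prenyl alkenes, the saturated ketone and the ring A phenoxides stay untouched under argon, the alcohol-free medium avoiding formation of methyl methanesulfonate that could O-methylate a phenoxide.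

**Compound list**

1 | 3-(4-hydroxyphenyl)propanoic acid | O=C(O)CCc1ccc(O)cc1 | starting material
2 | 3-[4-(methanesulfonyloxy)phenyl]propanoic acid | CS(=O)(=O)Oc1ccc(CCC(=O)O)cc1 | intermediate
3 | resorcinol | Oc1cccc(O)c1 | starting material
4 | difluoroboron chelate of ketone 5 (boron bridging O2' and the carbonyl oxygen; not isolated) | Oc1ccc2c(c1)O[B-](F)(F)[O+]=C2CCc1ccc(OS(C)(=O)=O)cc1 | intermediate
5 | 2',4'-dihydroxy-4-(methanesulfonyloxy)dihydrochalcone | O=C(CCc1ccc(OS(C)(=O)=O)cc1)c1ccc(O)cc1O | intermediate
6 | allyl bromide | C=CCBr | starting material
7 | 2',4'-bis(allyloxy)-4-(methanesulfonyloxy)dihydrochalcone | C=CCOc1ccc(C(=O)CCc2ccc(OS(C)(=O)=O)cc2)c(OCC=C)c1 | intermediate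
8 | 6-allyl-5-(allyloxy)-2-{3-[4-(methanesulfonyloxy)phenyl]propanoyl}cyclohexa-2,4-dien-1-one (C3'-allyl dienone, racemic at the transient sp3 carbon; not isolated) | C=CCOC1=CC=C(C(=O)CCc2ccc(OS(C)(=O)=O)cc2)C(=O)C1CC=C | intermediate
9 | 3'-allyl-4'-(allyloxy)-2'-hydroxy-4-(methanesulfonyloxy)dihydrochalcone (not isolated) | C=CCOc1ccc(C(=O)CCc2ccc(OS(C)(=O)=O)cc2)c(O)c1CC=C | intermediate
10 | 2,6-diallyl-3-hydroxy-4-{3-[4-(methanesulfonyloxy)phenyl]propanoyl}cyclohexa-2,4-dien-1-one (C5'-allyl dienone, racemic at the transient sp3 carbon; not isolated) | C=CCC1C=C(C(=O)CCc2ccc(OS(C)(=O)=O)cc2)C(O)=C(CC=C)C1=O | intermediate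
11 | 3',5'-diallyl-2',4'-dihydroxy-4-(methanesulfonyloxy)dihydrochalcone | C=CCc1cc(C(=O)CCc2ccc(OS(C)(=O)=O)cc2)c(O)c(CC=C)c1O | intermediate
12 | 2-methylbut-2-ene | CC=C(C)C | starting material
13 | 2',4'-dihydroxy-4-(methanesulfonyloxy)-3',5'-bis(3-methylbut-2-enyl)dihydrochalcone | CC(C)=CCc1cc(C(=O)CCc2ccc(OS(C)(=O)=O)cc2)c(O)c(CC=C(C)C)c1O | intermediate
14 | Gancaonin J | CC(C)=CCc1cc(C(=O)CCc2ccc(O)cc2)c(O)c(CC=C(C)C)c1O | target

**Step count**

Total steps: 6. Longest linear sequence: 6 steps (1 → 2 → 5 → 7 → 11 → 13 → 14).

**Steps most likely to fail, with fallbacks**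

1. Step 4 (double allyl migration). The second allyl group may stall on oxygen when it has to take the relayed path through a non-enolizable dienone, or the hot phenolic intermediates may cyclize or decompose before both shifts are complete.
Fallback, setting out from 5 and returning at 11: no allyl group is ever placed on O2', so only simple ortho shifts are needed. Compound 5 is mono-allylated with allyl bromide 6 (1.05 equiv) and K2CO3 in acetone at reflux, the hydrogen-bonded 2'-OH staying free, to give 4'-(allyloxy)-2'-hydroxy-4-(methanesulfonyloxy)dihydrochalcone F1. Heating F1 in 1,2-dichlorobenzene at 190 °C should move the allyl group mainly to C3' through the C3'-allyl dienone F2, giving 3'-allyl-2',4'-dihydroxy-4-(methanesulfonyloxy)dihydrochalcone F3. A second O4'-allylation of F3 with allyl bromide 6 under the same conditions gives compound 9, now isolated. Its only free ortho carbon is C5', so a second ortho-Claisen rearrangement through dienone 10 should lead to 11.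

2. Step 5 (double cross-metathesis). Exchange may stop at one of the two alkenes, ethylidene instead of isopropylidene may be transferred to give crotyl groups, or ruthenium hydride species may isomerize allyl to propenyl and then shorten the chain.
Fallback, setting out from 5 and returning at 13: the prenyl groups are attached directly by cross-coupling, so steps 3 to 5 are not needed. Compound 5 is iodinated at its two activated ring A positions with N-iodosuccinimide (2.1 equiv) in MeCN at room temperature to give 2',4'-dihydroxy-3',5'-diiodo-4-(methanesulfonyloxy)dihydrochalcone F4. A double Stille coupling of F4 with two equivalents of tributyl(3-methylbut-2-en-1-yl)stannane (CCCC[Sn](CCCC)(CCCC)CC=C(C)C) and Pd(PPh3)4 (zerovalent palladium) in DMF at 90 °C should give 13. The linear prenyl isomer is expected from reductive elimination at the less substituted allyl terminus.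

3. Step 6 (mesylate cleavage). Cleavage of the sulfonate may be slow, with air oxidation or base-induced degradation of the electron-rich diprenyl resorcinol ketone competing during the prolonged exposure.
Fallback, setting out from 11 and returning at 14: the sulfonate is removed before the prenyl groups exist. Compound 11 is treated with 2 M aq. NaOH in 1,4-dioxane at 60 °C, then dilute HCl, to give 3',5'-diallyl-2',4',4-trihydroxydihydrochalcone F5. Cross-metathesis of F5 with 2-methylbut-2-ene 12 (large excess) and the second-generation Grubbs catalyst RuCl2(=CHPh)(PCy3)(H2IMes), which tolerates free phenols, should give 14 directly.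

**Further compounds**

F1 | step 4 | 4'-(allyloxy)-2'-hydroxy-4-(methanesulfonyloxy)dihydrochalcone | C=CCOc1ccc(C(=O)CCc2ccc(OS(C)(=O)=O)cc2)c(O)c1
F2 | step 4 | 6-allyl-5-hydroxy-4-{3-[4-(methanesulfonyloxy)phenyl]propanoyl}cyclohexa-2,4-dien-1-one (C3'-allyl dienone, racemic at the transient sp3 carbon) | C=CCC1C(=O)C=CC(C(=O)CCc2ccc(OS(C)(=O)=O)cc2)=C1O
F3 | step 4 | 3'-allyl-2',4'-dihydroxy-4-(methanesulfonyloxy)dihydrochalcone | C=CCc1c(O)ccc(C(=O)CCc2ccc(OS(C)(=O)=O)cc2)c1O
F4 | step 5 | 2',4'-dihydroxy-3',5'-diiodo-4-(methanesulfonyloxy)dihydrochalcone | O=C(CCc1ccc(OS(C)(=O)=O)cc1)c1cc(I)c(O)c(I)c1O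
F5 | step 6 | 3',5'-diallyl-2',4',4-trihydroxydihydrochalcone | C=CCc1cc(C(=O)CCc2ccc(O)cc2)c(O)c(CC=C)c1O
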